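## Retrosynthetic overview

1. Target **24** is 3β-acetoxy-9α-hydroxylabd-13-en-15,16-olide (labdane numbering throughout). The butenolide is unmasked last from a 3-substituted furan (singlet oxygen, then borohydride), and the acetate comes from the free 3β-OH.
2. C11–C12 is cut to a 9α,11-spiro-epoxide and a furan-3-ylmethyl Grignard/copper reagent. The epoxide comes from the C9 ketone by methylenation and α-face epoxidation.
3. Key disconnection: C3–C4 of ring A, made by hydrogen-atom transfer to an isopropenyl group and 6-exo addition of the tertiary C4 radical to a C3 aldehyde.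
4. Feature used: C5 and its neighbour C4 are the stereocentre and isopropenyl carbon of (R)-carvone, whose enone carbons already carry the C9 oxygen and the C8 methyl of ring B. Only C10 (two alkylations) and the C3–C4 bond remain to be made.
5. Ring order: ring B (the carvone ring) → ring A (step 6) → butenolide ring (steps 12 and 13).

Key step: step 6

Remark: a carbon nucleophile is expected to add to the C9 ketone anti to the axial 10β-methyl and give the 9-epimer, so the C9 oxygen is instead delivered to the α face of a C9 methylene group and the side chain is attached at C11.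
Remark: the 3β-OH is carried unprotected from step 6 and acetylated once the tertiary 9-OH is in place.

## Route

Step 1
Reactants: 1 (R)-carvone
Product: 3 (5R)-2,6-dimethyl-5-(prop-1-en-2-yl)cyclohex-2-en-1-one (6-methylcarvone; mixture of C6 epimers), via lithium dienolate 2 (not isolated)
Conditions: LDA, THF, −78 °C; MeI, −78 → 0 °C
Reagents that add atoms: iodomethane CI
Why: Kinetic α′-deprotonation of the enone with LDA gives the cross-conjugated dienolate, whose C-methylation (enolate alkylation) installs the future C20 methyl; the configuration at this carbon is unimportant because it is planarised again in step 2.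

Step 2
Reactants: 3 6-methylcarvone; 4 allyl bromide
Product: 6 (5S,6S)-6-allyl-2,6-dimethyl-5-(prop-1-en-2-yl)cyclohex-2-en-1-one (allyl trans to isopropenyl), via lithium enolate 5 (not isolated)
Conditions: LDA, THF, −78 °C; then 4, DMPU, −78 → −20 °C
Reagents that add atoms: none
Why: Enolate alkylation in which allyl bromide approaches the tetrasubstituted enolate anti to the neighbouring isopropenyl group, so the quaternary C10 forms with the three-carbon chain trans and the methyl cis to the isopropenyl group, as a 5α-H/10β-CH3 trans-decalin requires.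

Step 3
Reactants: 6 allyl methyl enone
Product: 8 (2S,3S,6R)-2-allyl-2,6-dimethyl-3-(prop-1-en-2-yl)cyclohexan-1-one, via lithium enolate 7 (not isolated)
Conditions: L-Selectride, THF, −78 °C; then MeOH, −78 °C → rt
Reagents that add atoms: none
Why: Conjugate (1,4) hydride reduction by the bulky trialkylborohydride occurs at the unsubstituted β-carbon because the carbonyl is screened by the adjacent quaternary centre and the isolated alkenes are inert, and methoxide-mediated equilibration at C8 should place the methyl equatorial (8α) because the 8β epimer would be syn-diaxial to the axial C10 methyl.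

Step 4
Reactants: 8 allyl ketone
Product: 10 (2S,3S,6R)-2-(3-hydroxypropyl)-2,6-dimethyl-3-(prop-1-en-2-yl)cyclohexan-1-one, via alkyl(disiamyl)borane 9 (not isolated)
Conditions: Sia2BH (from BH3·THF and 2-methylbut-2-ene), THF, 0 °C; then NaOH, H2O2, 0 °C → rt
Reagents that add atoms: hydrogen peroxide OO
Why: Hydroboration–oxidation in which the dialkylborane adds anti-Markovnikov to the monosubstituted allyl alkene much faster than to the 1,1-disubstituted isopropenyl group next to a quaternary carbon or to the doubly α-branched ketone, and alkaline peroxide then converts C–B into the primary alcohol.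

Step 5
Reactants: 10 hydroxy ketone
Product: 11 3-[(1S,3R,6S)-1,3-dimethyl-2-oxo-6-(prop-1-en-2-yl)cyclohexyl]propanal
Conditions: Dess–Martin periodinane, CH2Cl2, 0 °C → rt
Reagents that add atoms: none
Why: Dess–Martin oxidation of the primary alcohol stops at the aldehyde under near-neutral conditions, so neither the C8 centre nor the base-sensitive 1,5-keto aldehyde is disturbed.

Step 6
Reactants: 11 keto aldehyde
Product: 12 (2R,4aS,6S,8aS)-6-hydroxy-2,5,5,8a-tetramethyloctahydronaphthalen-1(2H)-one (3β-hydroxy-4,4,8α,10β-tetramethyl-trans-decalin-9-one)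
Conditions: Fe(acac)3 (0.3 equiv), PhSiH3 (2.5 equiv), degassed EtOH, 60 °C
Reagents that add atoms: none
Why: The iron hydride formed from Fe(acac)3 and PhSiH3 transfers a hydrogen atom to the CH2 terminus of the isopropenyl group (Markovnikov MHAT), creating the second C4 methyl and a nucleophilic tertiary C4 radical that adds to the carbon of the C3 aldehyde, after which the alkoxy radical is reduced by Fe(II) and protonated by ethanol. The closest known reaction type is the iron-hydride reductive radical cyclisation of unactivated alkenes onto tethered carbonyl groups, here with an aldehyde as acceptor. Ring A closes in the 6-exo-trig mode through a chair transition state. Because the C1–C3 chain on C10 and the C4 radical on C5 are trans-diequatorial on the existing chair (C10 methyl axial), the new ring can only be trans-fused (5α-H, 10β-CH3), and the one new stereocentre C3 is set by that chair, in which the carbonyl oxygen should sit pseudo-equatorial, away from the axial 1α and 5α hydrogens, to give 3β-OH. The step needs hydrogen-atom transfer to the only alkene and trapping of the alkoxy radical before β-scission; the substrate secures the first (the hindered C9 ketone could only close a four-membered ring) and the reducing Fe(II)/ethanol medium should secure the second.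

Step 7
Reactants: 12 hydroxy decalone
Product: 13 3β-hydroxy-4,4,8α,10β-tetramethyl-9-methylidene-trans-decalin (5α-H; exocyclic C9=C11)
Conditions: Ph3PCH3Br (4.5 equiv), KOtBu (4.4 equiv), toluene, 100 °C
Reagents that add atoms: methyltriphenylphosphonium bromide C[P+](c1ccccc1)(c1ccccc1)c1ccccc1.[Br-]
Why: Wittig methylenation with excess salt-free ylide at elevated temperature should overcome the hindrance at C9 and tolerate the free 3-OH as its alkoxide, and enolisation toward C8 is harmless because the equatorial 8α-methyl is the thermodynamic epimer.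

Step 8
Reactants: 13 methylidene alcohol
Product: 14 9α,11-epoxide of 13 (spiro-oxirane at C9, oxirane oxygen α and C11 β, 3β-OH)
Conditions: dimethyldioxirane (acetone solution), CH2Cl2, 0 °C
Reagents that add atoms: dimethyldioxirane CC1(C)OO1
Why: Epoxidation under neutral conditions (so the acid-labile 2,2-disubstituted epoxide survives) should take place on the α face of the exocyclic C9=C11 bond because the β face is blocked by the axial 10β-methyl on the adjacent carbon, which sets C9 with oxygen α.

Step 9
Reactants: 15 furan-3-ylmethanol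
Product: 17 3-(chloromethyl)furan, via furan-3-ylmethyl methanesulfonate 16 (not isolated)
Conditions: MsCl, s-collidine, LiCl, DMF, 0 °C
Reagents that add atoms: lithium chloride [Li+].[Cl-]
Why: Mesylation followed by in situ SN2 displacement by chloride gives the furylmethyl chloride without the acid that the furan would not tolerate.

Step 10
Reactants: 14 spiro-epoxide; 17 3-(chloromethyl)furan
Product: 19 15,16-epoxylabda-13(16),14-diene-3β,9α-diol (9β-[2-(furan-3-yl)ethyl] side chain), via (furan-3-ylmethyl)magnesium chloride 18 (not isolated)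
Conditions: 17 (3 equiv), Mg, THF, 0 °C; then CuI (15 mol%), 14, THF, −30 → 0 °C; aq. NH4Cl
Reagents that add atoms: none
Why: Copper-catalysed SN2 opening of the 2,2-disubstituted epoxide by the Grignard reagent occurs at the unsubstituted C11 terminus, forming C11–C12 while the C9–O bond and hence the 9α configuration are untouched; one equivalent of reagent is consumed by the 3-OH.

Step 11
Reactants: 19 furan diol
Product: 20 3β-acetoxy-15,16-epoxylabda-13(16),14-dien-9α-ol
Conditions: Ac2O, pyridine, DMAP (cat.), CH2Cl2, rt
Reagents that add atoms: acetic anhydride CC(=O)OC(C)=O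
Why: Acylation esterifies only the secondary equatorial 3β-OH, because the tertiary 9α-OH flanked by C8 and the quaternary C10 is too hindered to react at room temperature.

Step 12
Reactants: 20 furan acetate
Product: 22 3β-acetoxy-9α,16-dihydroxylabd-13-en-15,16-olide (γ-hydroxybutenolide; C16 epimers), via furan endoperoxide 21 (not isolated)
Conditions: O2, hν (visible), rose bengal (cat.), iPr2NEt, CH2Cl2, −78 °C
Reagents that add atoms: dioxygen O=O
Why: [4+2] cycloaddition of singlet oxygen across the furan gives the endoperoxide, and the hindered amine removes the less encumbered bridgehead hydrogen at C15 (remote from the C13 substituent) in a Kornblum–DeLaMare-type fragmentation, so the carbonyl appears at C15 and the hydroxyl at C16 as the target lactone requires.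

Step 13
Reactants: 22 γ-hydroxybutenolide
Product: 24 3β-acetoxy-9α-hydroxylabd-13-en-15,16-olide (target), via sodium hydroxy enoate 23 (not isolated)
Conditions: NaBH4, EtOH, 0 °C; then 1 M HCl to pH 3, rt
Reagents that add atoms: none
Why: The γ-hydroxybutenolide is in equilibrium with its ring-opened (Z)-formyl carboxylate, whose aldehyde is reduced chemoselectively by borohydride (the carboxylate-deactivated alkene, the acetate at 0 °C and the tertiary alcohol are spared), and acidification closes the hydroxy acid to the butenolide.

## Compound list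

1 | (R)-carvone, (5R)-2-methyl-5-(prop-1-en-2-yl)cyclohex-2-en-1-one | CC1=CC[C@H](CC1=O)C(C)=C | starting material
2 | lithium dienolate of 1 (α′ enolate) | [Li]OC1=C[C@H](C(C)=C)CC=C1C | intermediate (not isolated)
3 | (5R)-2,6-dimethyl-5-(prop-1-en-2-yl)cyclohex-2-en-1-one (C6 epimers) | O=C1C(C)=CC[C@@H](C(C)=C)C1C | intermediate
4 | allyl bromide | C=CCBr | starting material
5 | lithium enolate of 3 | [Li]OC1=C(C)[C@H](C(C)=C)CC=C1C | intermediate (not isolated)
6 | (5S,6S)-6-allyl-2,6-dimethyl-5-(prop-1-en-2-yl)cyclohex-2-en-1-one | C=CC[C@@]1(C)[C@H](C(C)=C)CC=C(C)C1=O | intermediate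
7 | lithium enolate from conjugate reduction of 6 | C=CC[C@@]1(C)[C@H](C(C)=C)CCC(C)=C1O[Li] | intermediate (not isolated)
8 | (2S,3S,6R)-2-allyl-2,6-dimethyl-3-(prop-1-en-2-yl)cyclohexan-1-one | C=CC[C@@]1(C)[C@H](C(C)=C)CC[C@@H](C)C1=O | intermediate
9 | {3-[(1S,3R,6S)-1,3-dimethyl-2-oxo-6-(prop-1-en-2-yl)cyclohexyl]propyl}bis(3-methylbutan-2-yl)borane | CC(C)C(C)B(CCC[C@@]1(C)[C@H](C(C)=C)CC[C@@H](C)C1=O)C(C)C(C)C | intermediate (not isolated)
10 | (2S,3S,6R)-2-(3-hydroxypropyl)-2,6-dimethyl-3-(prop-1-en-2-yl)cyclohexan-1-one | OCCC[C@@]1(C)[C@H](C(C)=C)CC[C@@H](C)C1=O | intermediate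
11 | 3-[(1S,3R,6S)-1,3-dimethyl-2-oxo-6-(prop-1-en-2-yl)cyclohexyl]propanal (3,4-seco precursor) | O=CCC[C@@]1(C)[C@H](C(C)=C)CC[C@@H](C)C1=O | intermediate
12 | (2R,4aS,6S,8aS)-6-hydroxy-2,5,5,8a-tetramethyloctahydronaphthalen-1(2H)-one (3β-hydroxy-4,4,8α,10β-tetramethyl-trans-decalin-9-one) | O[C@H]1CC[C@@]2(C)[C@@H](CC[C@@H](C)C2=O)C1(C)C | intermediate
13 | 3β-hydroxy-4,4,8α,10β-tetramethyl-9-methylidene-trans-decalin (5α-H) | O[C@H]1CC[C@@]2(C)[C@@H](CC[C@@H](C)C2=C)C1(C)C | intermediate
14 | 9α,11-epoxide of 13 (spiro-oxirane, O on the α face) | O[C@H]1CC[C@@]2(C)[C@@H](CC[C@@H](C)[C@]23CO3)C1(C)C | intermediate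
15 | furan-3-ylmethanol | OCc1ccoc1 | starting material
16 | furan-3-ylmethyl methanesulfonate | CS(=O)(=O)OCc1ccoc1 | intermediate (not isolated)
17 | 3-(chloromethyl)furan | ClCc1ccoc1 | intermediate
18 | (furan-3-ylmethyl)magnesium chloride | Cl[Mg]Cc1ccoc1 | intermediate (not isolated)
19 | 15,16-epoxylabda-13(16),14-diene-3β,9α-diol | O[C@H]1CC[C@@]2(C)[C@@H](CC[C@@H](C)[C@]2(O)CCc2ccoc2)C1(C)C | intermediate
20 | 3β-acetoxy-15,16-epoxylabda-13(16),14-dien-9α-ol | CC(=O)O[C@H]1CC[C@@]2(C)[C@@H](CC[C@@H](C)[C@]2(O)CCc2ccoc2)C1(C)C | intermediate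
21 | 2,5-endoperoxide of the furan ring of 20 (2,3,7-trioxabicyclo[2.2.1]hept-5-ene) | CC(=O)O[C@H]1CC[C@@]2(C)[C@@H](CC[C@@H](C)[C@]2(O)CCC2=CC3OOC2O3)C1(C)C | intermediate (not isolated)
22 | 3β-acetoxy-9α,16-dihydroxylabd-13-en-15,16-olide (C16 epimers) | CC(=O)O[C@H]1CC[C@@]2(C)[C@@H](CC[C@@H](C)[C@]2(O)CCC2=CC(=O)OC2O)C1(C)C | intermediate
23 | sodium (Z)-4-hydroxybut-2-enoate form of the side chain (ring-opened, reduced 22) | CC(=O)O[C@H]1CC[C@@]2(C)[C@@H](CC[C@@H](C)[C@]2(O)CC/C(CO)=C/C(=O)[O-])C1(C)C.[Na+] | intermediate (not isolated)
24 | (3S,5S,8R,9R,10S)-3β-acetoxy-9α-hydroxylabd-13-en-15,16-olide | CC(=O)O[C@H]1CC[C@@]2(C)[C@@H](CC[C@@H](C)[C@]2(O)CCC2=CC(=O)OC2)C1(C)C | target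

## Step count and risks

Total steps: 13. Longest linear sequence: 12 (steps 1–8 and 10–13 from (R)-carvone; step 9 is a one-step side branch).

**Step 6 (key cyclisation).** The tertiary C4 radical may be reduced to the isopropyl compound, or the alkoxy radical may fragment back before it is trapped. Attack on the two faces of the aldehyde may also be poorly differentiated.
Fallback: it sets out from alcohol 10 and returns at 12. Markovnikov addition of anhydrous HBr (CH2Cl2, −20 °C) to the isopropenyl group should give the tertiary bromide F1. Dess–Martin oxidation should then give the bromo aldehyde F2. Tin hydride radical cyclisation (Bu3SnH, AIBN, benzene, 80 °C, slow addition) generates the same C4 radical by bromine abstraction and closes the same C3–C4 bond 6-exo. This should give 12 together with its 3α-epimer F3. The mixture is converged by Dess–Martin oxidation to the 3,9-dione F4. NaBH4 (MeOH, −40 °C) should then reduce only the less hindered C3 ketone by axial hydride delivery from the α face (the 4β-methyl blocks the β face), returning 12.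

**Step 10 (epoxide opening).** SN2 attack at the neopentyl-type C11 may be slow enough that magnesium-salt-promoted rearrangement of the epoxide to a C9 aldehyde competes. The ambident furylmethyl metal may also couple through a ring carbon.
Fallback: it sets out from alkene 13 (and chloride 17) and returns at 19. Dihydroxylation (OsO4 cat., NMO, acetone/H2O) on the same α face should give the 3β,9α,11-triol F5. Selective oxidation of the primary alcohol (TEMPO, PhI(OAc)2, CH2Cl2) should give the 9α-hydroxy 11-aldehyde F6. Heating 17 with PPh3 in toluene gives (furan-3-ylmethyl)triphenylphosphonium chloride F7. Its ylide (KHMDS, THF, −78 °C, excess to cover the two hydroxyls) should convert F6 by Wittig olefination into the C11=C12 alkene F8. Diimide (TsNHNH2, NaOAc, DME/H2O, reflux) should then saturate only this disubstituted alkene and return 19. C11–C12 is thus made at an sp2 aldehyde carbon, and the furan unit reacts only through its exocyclic carbon.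

**Step 7 (methylenation).** Steric shielding of C9 by C10 and C8 and enolisation toward C8 by the basic ylide may stall the olefination.
Fallback: it sets out from 12 and returns at 13. Addition of the small, weakly basic Me3SiCH2Li with anhydrous CeCl3 (THF, −78 → 0 °C) should give the β-hydroxysilane F9 (either C9 epimer serves). Peterson elimination with KH (THF, rt) should then give 13.

## Further compounds

F1 | step 6 | 3-(2-bromopropan-2-yl)-2-(3-hydroxypropyl)-2,6-dimethylcyclohexan-1-one (HBr adduct of 10) | OCCC[C@@]1(C)[C@H](C(C)(C)Br)CC[C@@H](C)C1=O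
F2 | step 6 | 3-[6-(2-bromopropan-2-yl)-1,3-dimethyl-2-oxocyclohexyl]propanal | O=CCC[C@@]1(C)[C@H](C(C)(C)Br)CC[C@@H](C)C1=O
F3 | step 6 | 3α-epimer of 12 | O[C@@H]1CC[C@@]2(C)[C@@H](CC[C@@H](C)C2=O)C1(C)C
F4 | step 6 | 4,4,8α,10β-tetramethyl-trans-decalin-3,9-dione | O=C1CC[C@@]2(C)[C@@H](CC[C@@H](C)C2=O)C1(C)C
F5 | step 10 | 9-(hydroxymethyl)-4,4,8α,10β-tetramethyl-trans-decalin-3β,9α-diol | O[C@H]1CC[C@@]2(C)[C@@H](CC[C@@H](C)[C@]2(O)CO)C1(C)C
F6 | step 10 | 3β,9α-dihydroxy-4,4,8α,10β-tetramethyl-trans-decalin-9-carbaldehyde | O[C@H]1CC[C@@]2(C)[C@@H](CC[C@@H](C)[C@]2(O)C=O)C1(C)C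
F7 | step 10 | (furan-3-ylmethyl)triphenylphosphonium chloride | [Cl-].c1ccc(cc1)[P+](Cc1ccoc1)(c1ccccc1)c1ccccc1
F8 | step 10 | 15,16-epoxylabda-11,13(16),14-triene-3β,9α-diol (E/Z mixture) | O[C@H]1CC[C@@]2(C)[C@@H](CC[C@@H](C)[C@]2(O)C=Cc2ccoc2)C1(C)C
F9 | step 7 | 9-[(trimethylsilyl)methyl]-4,4,8α,10β-tetramethyl-trans-decalin-3β,9-diol | O[C@H]1CC[C@@]2(C)[C@@H](CC[C@@H](C)C2(O)C[Si](C)(C)C)C1(C)C
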